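The route rests on a formal [3+2] annulation that joins the O1–C2–C3 unit of the dihydrofuran ring (ring B) to the adjacent carbons C7a and C3a of the benzene ring (ring A). An ortho-fluoroaryl Grignard reagent, made from a 3-bromo-4-fluorophenyl carbinol, adds under chelation control to an (S)-alpha-triethylsilyloxy aldehyde (C3a–C3 bond, C3 stereocentre). The silyl group then shifts to the new alkoxide and the released C2 alkoxide displaces fluoride (O1–C7a bond). The step exploits the 1,2-oxygen/carbon pattern at C7a/C3a, the para relationship of O1 to the C5 side chain and the cis C2/C3 relationship. Esterification, acetylation and allylic oxidation finish the molecule.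

Key step: step 5

Remark: the target is read as (2S,3S) with the C2 and C3 substituents cis on ring B, (R) at the benzylic ester carbon and a (Z)-enoate (angelate); atom numbers are those of 1-benzofuran.

Step 1
Reactants: 1 1-(3-bromo-4-fluorophenyl)ethanone
Product: 2 (1R)-1-(3-bromo-4-fluorophenyl)ethan-1-ol
Conditions: RuCl[(R,R)-TsDPEN](p-cymene) (0.5 mol %), HCO2H/Et3N (5:2), 30 °C
Reagents that add atoms: none
Why: Noyori asymmetric transfer hydrogenation of an aryl methyl ketone, in which the (R,R)-ligand should deliver hydride to the face that gives the (R)-carbinol while the C–Br and C–F bonds stay inert.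

Step 2
Reactants: 3 3-methylbut-2-en-1-ol
Product: 4 [(2R)-3,3-dimethyloxiran-2-yl]methanol
Conditions: Ti(OiPr)4 (5 mol %), D-(−)-diisopropyl tartrate (6 mol %), t-BuOOH, 4 Å molecular sieves, CH2Cl2, −20 °C
Reagents that add atoms: tert-butyl hydroperoxide CC(C)(C)OO
Why: Katsuki–Sharpless asymmetric epoxidation of an allylic alcohol, in which the D-(−)-tartrate catalyst should transfer oxygen to the face that gives the (2R)-epoxide (mirror image of the (2S) series obtained with L-(+)-tartrate).

Step 3
Reactants: 4 [(2R)-3,3-dimethyloxiran-2-yl]methanol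
Product: 5 (2S)-3-methyl-1,2-bis(triethylsilyloxy)but-3-ene
Conditions: Et3SiOTf (2.3 equiv), DBU (2.5 equiv), toluene, −20 °C to rt
Reagents that add atoms: triethylsilyl trifluoromethanesulfonate CC[Si](CC)(CC)OS(=O)(=O)C(F)(F)F
Why: The primary alcohol is silylated and the silyl triflate/amidine pair isomerises the trisubstituted epoxide to the allyl silyl ether (opening at the tertiary carbon, proton loss from a methyl group); the C2–O bond is never broken, so the centre is retained and is named (S) only because the priorities change.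

Step 4
Reactants: 5 (2S)-3-methyl-1,2-bis(triethylsilyloxy)but-3-ene
Product: 6 (2S)-3-methyl-2-(triethylsilyloxy)but-3-enal
Conditions: (COCl)2, DMSO, CH2Cl2, −78 to −40 °C; then Et3N, −78 to 0 °C; used crude at once
Reagents that add atoms: none
Why: Swern oxidation, which should convert the primary triethylsilyl ether directly into the aldehyde while the more hindered secondary silyl ether stays; low temperature and immediate use protect the alpha stereocentre, which is allylic and alpha to the carbonyl.

Step 5
Reactants: 2 (1R)-1-(3-bromo-4-fluorophenyl)ethan-1-ol, 6 (2S)-3-methyl-2-(triethylsilyloxy)but-3-enal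
Product: 11 (1R)-1-[(2S,3S)-2-(prop-1-en-2-yl)-3-(triethylsilyloxy)-2,3-dihydro-1-benzofuran-5-yl]ethan-1-ol, via aryllithium 7 (not isolated), via aryl Grignard 8 (not isolated), via syn magnesium alkoxide 9 (not isolated), via silyl-shifted potassium alkoxide 10 (not isolated)
Conditions: 2, n-BuLi (2.1 equiv), Et2O/toluene, −78 °C; MgBr2·OEt2 (1.2 equiv); 6, −78 to −30 °C; then KOtBu (3.5 equiv), DMPU, 70 °C; aq NH4Cl
Reagents that add atoms: none
Why: Bromine–lithium exchange on the lithium alkoxide of 2 and transmetalation give the ortho-fluoroaryl Grignard 8, which adds to aldehyde 6 through a Cram chelate (magnesium bridging the aldehyde oxygen and the small triethylsilyloxy oxygen), so the aryl group enters anti to the isopropenyl group and creates C3 as (S), syn to the C2 oxygen; KOtBu/DMPU then triggers a 1,2 oxygen-to-oxygen silyl shift (9 to 10) and the freed C2 alkoxide displaces fluoride at C7a by intramolecular SNAr. The closest known reaction types are chelation-controlled Grignard addition to alpha-oxygenated aldehydes, base-induced silyl migration between vicinal oxygens and alkoxide SNAr cyclisation of 2-fluoroaryl alkanols, here run as one anionic cascade. Ring B closes in a 5-exo mode by addition–elimination at the sp2 carbon C7a. C2 is carried unchanged from 6 and C3 is set by the chelate, so the cis (2S,3S) arrangement follows from syn addition; carbon–carbon bond formation before carbon–oxygen bond formation is chosen because closure of a preformed aryl ether onto the aldehyde would be expected to favour the trans isomer. The step needs chelate-controlled over Felkin-type attack, which the small silyl group, the magnesium counter-ion and the weakly coordinating medium should secure. It also needs a single regiochemistry, fixed by Br at C3a and F at C7a of 2 (F para to the side chain) and by the fact that only the C2 oxygen can reach C7a through a five-membered transition state.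

Step 6
Reactants: 11 (1R)-1-[(2S,3S)-2-(prop-1-en-2-yl)-3-(triethylsilyloxy)-2,3-dihydro-1-benzofuran-5-yl]ethan-1-ol, 12 angelic acid [(2Z)-2-methylbut-2-enoic acid]
Product: 14 (1R)-1-[(2S,3S)-2-(prop-1-en-2-yl)-3-(triethylsilyloxy)-2,3-dihydro-1-benzofuran-5-yl]ethyl (2Z)-2-methylbut-2-enoate, via mixed anhydride 13 (not isolated)
Conditions: 12, 2,4,6-trichlorobenzoyl chloride, Et3N, toluene, rt; then 11, toluene, 75 °C (no DMAP)
Reagents that add atoms: none
Why: Yamaguchi esterification through the hindered mixed anhydride, run without a nucleophilic catalyst so that the (Z)-enoate should not isomerise to the tiglate; acylation at oxygen leaves the (R)-carbinol centre untouched.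

Step 7
Reactants: 14 (1R)-1-[(2S,3S)-2-(prop-1-en-2-yl)-3-(triethylsilyloxy)-2,3-dihydro-1-benzofuran-5-yl]ethyl (2Z)-2-methylbut-2-enoate
Product: 16 (1R)-1-[(2S,3S)-3-(acetyloxy)-2-(prop-1-en-2-yl)-2,3-dihydro-1-benzofuran-5-yl]ethyl (2Z)-2-methylbut-2-enoate, via free C3 alcohol 15 (not isolated)
Conditions: HF·pyridine, pyridine, THF, 0 °C; then Ac2O (excess), rt
Reagents that add atoms: acetic anhydride CC(=O)OC(C)=O
Why: Fluoride cleavage of the secondary silyl ether and acetylation of the liberated alcohol in one pyridine-buffered pot; no stereocentre is touched, and the absence of strong base or strong acid should avoid elimination of the cis C3 oxygen function toward the benzofuran.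

Step 8
Reactants: 16 (1R)-1-[(2S,3S)-3-(acetyloxy)-2-(prop-1-en-2-yl)-2,3-dihydro-1-benzofuran-5-yl]ethyl (2Z)-2-methylbut-2-enoate
Product: 17 (1R)-1-[(2S,3S)-3-(acetyloxy)-2-(3-oxoprop-1-en-2-yl)-2,3-dihydro-1-benzofuran-5-yl]ethyl (2Z)-2-methylbut-2-enoate
Conditions: SeO2 (1.2 equiv), 1,4-dioxane, 60 °C
Reagents that add atoms: selenium dioxide O=[Se]=O
Why: Riley allylic oxidation (ene reaction, [2,3]-sigmatropic shift, further oxidation) should convert the methyl group of the 1,1-disubstituted alkene into the formyl group, sparing the electron-poor angelate alkene and the less reactive allylic methine C2–H.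

Compound list
1 | 1-(3-bromo-4-fluorophenyl)ethanone | CC(=O)c1ccc(F)c(Br)c1 | starting material
2 | (1R)-1-(3-bromo-4-fluorophenyl)ethan-1-ol | Brc1cc([C@@H](C)O)ccc1F | intermediate
3 | 3-methylbut-2-en-1-ol | CC(C)=CCO | starting material
4 | [(2R)-3,3-dimethyloxiran-2-yl]methanol | OC[C@H]1OC1(C)C | intermediate
5 | (2S)-3-methyl-1,2-bis(triethylsilyloxy)but-3-ene | C=C(C)[C@@H](CO[Si](CC)(CC)CC)O[Si](CC)(CC)CC | intermediate
6 | (2S)-3-methyl-2-(triethylsilyloxy)but-3-enal | C=C(C)[C@@H](C=O)O[Si](CC)(CC)CC | intermediate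
7 | lithium (1R)-1-(4-fluoro-3-lithiophenyl)ethan-1-olate | [Li]c1cc([C@@H](C)O[Li])ccc1F | intermediate
8 | bromo{2-fluoro-5-[(1R)-1-(lithiooxy)ethyl]phenyl}magnesium | Br[Mg]c1cc([C@@H](C)O[Li])ccc1F | intermediate
9 | bromomagnesium (1S,2S)-1-{2-fluoro-5-[(1R)-1-(lithiooxy)ethyl]phenyl}-3-methyl-2-(triethylsilyloxy)but-3-en-1-olate | C=C(C)[C@H](O[Si](CC)(CC)CC)[C@@H](O[Mg]Br)c1cc([C@@H](C)O[Li])ccc1F | intermediate
10 | dipotassium (1S,2S)-1-{2-fluoro-5-[(1R)-1-oxidoethyl]phenyl}-3-methyl-1-(triethylsilyloxy)but-3-en-2-olate | C=C(C)[C@H]([O-])[C@@H](O[Si](CC)(CC)CC)c1cc([C@@H](C)[O-])ccc1F.[K+].[K+] | intermediate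
11 | (1R)-1-[(2S,3S)-2-(prop-1-en-2-yl)-3-(triethylsilyloxy)-2,3-dihydro-1-benzofuran-5-yl]ethan-1-ol | C=C(C)[C@@H]1Oc2ccc([C@@H](C)O)cc2[C@@H]1O[Si](CC)(CC)CC | intermediate
12 | angelic acid, (2Z)-2-methylbut-2-enoic acid | C/C=C(/C)C(=O)O | starting material
13 | (2Z)-2-methylbut-2-enoic 2,4,6-trichlorobenzoic anhydride | C/C=C(/C)C(=O)OC(=O)c1c(Cl)cc(Cl)cc1Cl | intermediate
14 | (1R)-1-[(2S,3S)-2-(prop-1-en-2-yl)-3-(triethylsilyloxy)-2,3-dihydro-1-benzofuran-5-yl]ethyl (2Z)-2-methylbut-2-enoate | C=C(C)[C@@H]1Oc2ccc([C@@H](C)OC(=O)/C(C)=C\C)cc2[C@@H]1O[Si](CC)(CC)CC | intermediate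
15 | (1R)-1-[(2S,3S)-3-hydroxy-2-(prop-1-en-2-yl)-2,3-dihydro-1-benzofuran-5-yl]ethyl (2Z)-2-methylbut-2-enoate | C=C(C)[C@@H]1Oc2ccc([C@@H](C)OC(=O)/C(C)=C\C)cc2[C@@H]1O | intermediate
16 | (1R)-1-[(2S,3S)-3-(acetyloxy)-2-(prop-1-en-2-yl)-2,3-dihydro-1-benzofuran-5-yl]ethyl (2Z)-2-methylbut-2-enoate | C=C(C)[C@@H]1Oc2ccc([C@@H](C)OC(=O)/C(C)=C\C)cc2[C@@H]1OC(C)=O | intermediate
17 | (1R)-1-[(2S,3S)-3-(acetyloxy)-2-(3-oxoprop-1-en-2-yl)-2,3-dihydro-1-benzofuran-5-yl]ethyl (2Z)-2-methylbut-2-enoate | C=C(C=O)[C@@H]1Oc2ccc([C@@H](C)OC(=O)/C(C)=C\C)cc2[C@@H]1OC(C)=O | target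

Total step count: 8. Longest linear sequence: 7 steps (steps 2, 3, 4, 5, 6, 7, 8, from 3-methylbut-2-en-1-ol).

Steps most likely to fail

Step 5. Non-chelated (Felkin-type) attack may compete with the magnesium chelate and erode facial selectivity at C3, and closure at the unactivated C–F carbon may lag behind loss of the silyl group. The fallback sets out from 2 and 6 and comes back at 11; it sets C3 by catalyst-controlled reduction and forms the two ring bonds in separate operations. The dilithio species 7 (n-BuLi, THF, −78 °C) is added to 6 without stereocontrol to give the C1-epimeric diols 1-{2-fluoro-5-[(1R)-1-hydroxyethyl]phenyl}-3-methyl-2-(triethylsilyloxy)but-3-en-1-ol F1. Dess–Martin periodinane (NaHCO3, CH2Cl2) oxidises both carbinols to the diketone (2S)-1-(5-acetyl-2-fluorophenyl)-3-methyl-2-(triethylsilyloxy)but-3-en-1-one F2. RuCl[(R,R)-TsDPEN](p-cymene) with HCO2H/Et3N should then reduce both aryl ketones under catalyst control, restoring the (R) side-chain carbinol and giving the (1S) benzylic alcohol (matched with Felkin attack of hydride anti to the silyloxy group), that is the syn diol (1S,2S)-1-{2-fluoro-5-[(1R)-1-hydroxyethyl]phenyl}-3-methyl-2-(triethylsilyloxy)but-3-en-1-ol F3. KOtBu in DMPU at 70 °C (silyl shift, SNAr) converts F3 into 11.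

Step 8. The benzylic acetate may ionise or eliminate toward the benzofuran under hot, acidic selenium conditions, and oxidation may stray to the allylic C2–H. The fallback sets out from 16 and comes back at 17, splitting the oxidation into two mild stages with different oxidants. Catalytic SeO2 with t-BuOOH in CH2Cl2 at 0 °C should stop at the allylic alcohol (1R)-1-[(2S,3S)-3-(acetyloxy)-2-(3-hydroxyprop-1-en-2-yl)-2,3-dihydro-1-benzofuran-5-yl]ethyl (2Z)-2-methylbut-2-enoate F4, which is isolated and oxidised with MnO2 in CH2Cl2 at rt to 17.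

Step 3. A hydride shift in the ring-opened intermediate (semipinacol path to a ketone) or proton loss from C2 instead of a methyl group may divert the epoxide opening. The fallback sets out from 4 and comes back at 5, replacing Lewis-acid opening by base-mediated syn elimination. Et3SiCl/imidazole gives the silyl ether triethyl{[(2R)-3,3-dimethyloxiran-2-yl]methoxy}silane F5. Diethylaluminium 2,2,6,6-tetramethylpiperidide (from Et2AlCl and lithium 2,2,6,6-tetramethylpiperidide, toluene, 0 °C) isomerises it to the allylic alcohol (2S)-3-methyl-1-(triethylsilyloxy)but-3-en-2-ol F6. Et3SiCl/imidazole then gives 5.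

Further compounds
F1 | step 5 | 1-{2-fluoro-5-[(1R)-1-hydroxyethyl]phenyl}-3-methyl-2-(triethylsilyloxy)but-3-en-1-ol, (2S), mixture of C1 epimers | C=C(C)[C@H](O[Si](CC)(CC)CC)C(O)c1cc([C@@H](C)O)ccc1F
F2 | step 5 | (2S)-1-(5-acetyl-2-fluorophenyl)-3-methyl-2-(triethylsilyloxy)but-3-en-1-one | C=C(C)[C@H](O[Si](CC)(CC)CC)C(=O)c1cc(C(C)=O)ccc1F
F3 | step 5 | (1S,2S)-1-{2-fluoro-5-[(1R)-1-hydroxyethyl]phenyl}-3-methyl-2-(triethylsilyloxy)but-3-en-1-ol | C=C(C)[C@H](O[Si](CC)(CC)CC)[C@@H](O)c1cc([C@@H](C)O)ccc1F
F4 | step 8 | (1R)-1-[(2S,3S)-3-(acetyloxy)-2-(3-hydroxyprop-1-en-2-yl)-2,3-dihydro-1-benzofuran-5-yl]ethyl (2Z)-2-methylbut-2-enoate | C=C(CO)[C@@H]1Oc2ccc([C@@H](C)OC(=O)/C(C)=C\C)cc2[C@@H]1OC(C)=O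
F5 | step 3 | triethyl{[(2R)-3,3-dimethyloxiran-2-yl]methoxy}silane | CC[Si](CC)(CC)OC[C@H]1OC1(C)C
F6 | step 3 | (2S)-3-methyl-1-(triethylsilyloxy)but-3-en-2-ol | C=C(C)[C@@H](CO[Si](CC)(CC)CC)O
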